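A small charge of free catalyst, 50 mM against 0.99 M of starting material, has to turn over many times.

starting material 0.99 M; reagent 1.48 M; free catalyst 50 mM; time 1.5 min

    catalyst intermediate C ⇌ free catalyst + target (K1 = 1.3 M, k1 = 1.5 s⁻¹)
    starting material + catalyst intermediate B → catalyst intermediate C (k2 = 1.1 M⁻¹ s⁻¹)
    catalyst intermediate A ⇌ by-product + catalyst intermediate B (K3 = 0.16 M, k3 = 2.0 s⁻¹)
    reagent + free catalyst → catalyst intermediate A (k4 = 1.3 M⁻¹ s⁻¹)
    starting material + target ⇌ idle adduct, settled at all times (K5 = 0.87 M⁻¹)

- amount of target at 1.5 min, in percent of the starting material charged
- amount of target if the flask were left three thousand times as long, in percent of the starting material charged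

Treat the catalyst forms as balanced, since their half-lives of 0.35 s to 0.64 s are far shorter than the run. Drop the way back from free catalyst and target, and hold reagent at its charge. Each turn then costs a series of delays. The first is a fixed delay S, the summed inverse rates of reagent loading, by-product loss and target release, 1.69 s. The second is a capture delay, (1 + x/K)/(k a). Here x is the target made and also the by-product made, a is free starting material, k is 1.1 M⁻¹ s⁻¹ and K is 0.16 M.

Now define the catalyst budget, here 4.50 M·s, as catalyst charge times time. Summing the delays over x gives the budget a given x needs.

First take the flask without adduct, where a = c − x and c is the charge. The sum closes: S x + [(1 + c/K) ln(c/(c − x)) − x/K]/k. That reaches 50.0% in 0.850 min and 70.0% in 1.70 min. Interpolating to the asked time gives 65.3%.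

Then take the opposite extreme, an adduct so tight that each target holds one starting material. There a = c − 2x, which reaches zero at 50.0%. The real binding strength at the start is 0.86, near one, so take the middle: 57.6%. For the long run, reagent exceeds starting material and both are taken up irreversibly, so expect 100%.

The forecast says 58% and 100%: “given enough time all the starting material ends up as target”.

The flask gives 59.4% and 100%. Put 59.4% into the adduct-free sum: it asks for 78.7% of the budget, with idle adduct at 23.5%. Now cut free catalyst to 0.013 M. The neighbouring flask's budget shrinks to 1.17 M·s, and its target reaches 28.5%. The same sum asks for 91.0% of that budget, with idle adduct at 19.7%.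

The constants used here are assumed; what happens was integrated by code.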